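**Retrosynthetic overview**
1. Target ⇒ triol: the acetate goes on last, on the least hindered (side-chain, allylic) hydroxyl.
2. The seven-membered ring is closed last, at the C(=CH2)–CH2 bond, by nickel-mediated coupling of a primary alkyl radical with an alkenyl iodide. The cyclopentene ring comes first, intact, from a chiral cyclopentenone.
3. Tertiary carbinol ⇒ chelation-controlled MeMgBr addition to the cyclopentenone. Ring-to-carbinol bond ⇒ anti aldol of the enone α′-enolate with a lactol (masked hydroxy-aldehyde).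
4. Lactol ⇒ 3,4-trans-4,6-cis δ-lactone holding all three side-chain stereocentres ⇒ vinylogous Mukaiyama aldol (prenal + senecioate dienolate), CuH reduction, enolate alkylation.
5. Iodovinyl enone ⇒ (S)-4-silyloxycyclopentenone by cuprate addition–elimination and iododesilylation.

Assumption: 12 is bought as its silyl ether (seven atoms other than hydrogen without the protecting group), and the hand of Tol-BINAP in step 2 is the one that gives the 6R lactone.

**Route**

Step 1
Reactants: 1 methyl 3-methylbut-2-enoate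
Product: 3 [(1-methoxy-3-methylbuta-1,3-dien-1-yl)oxy]trimethylsilane, via lithium dienolate 2 (not isolated)
Conditions: LiN(i-Pr)2, THF, −78 °C; Me3SiCl, −78 °C to rt
Reagents that add atoms: chlorotrimethylsilane, C[Si](C)(C)Cl
Why: γ-Deprotonation of the senecioate and O-silylation of the dienolate (silyl ketene acetal formation); no stereocentre is made.

Step 2
Reactants: 3 [(1-methoxy-3-methylbuta-1,3-dien-1-yl)oxy]trimethylsilane; 4 3-methylbut-2-enal
Product: 6 (6R)-4-methyl-6-(2-methylprop-1-en-1-yl)-5,6-dihydro-2H-pyran-2-one, via copper aldolate 5 (not isolated)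
Conditions: Cu(O3SCF3)2 (10 mol%), (R)-Tol-BINAP (11 mol%), Bu4N[Ph3SiF2] (20 mol%), THF, rt
Reagents that add atoms: none
Why: Catalytic asymmetric vinylogous Mukaiyama aldol (copper fluoride/Tol-BINAP): the chiral copper dienolate adds through its γ-carbon to one face of the enal (sets 6R), and the Z-aldolate lactonises with loss of methoxide.

Step 3
Reactants: 6 (6R)-4-methyl-6-(2-methylprop-1-en-1-yl)-5,6-dihydro-2H-pyran-2-one
Product: 7 (4R,6R)-4-methyl-6-(2-methylprop-1-en-1-yl)oxan-2-one
Conditions: [(Ph3P)CuH]6 (0.35 equiv), H2O (2 equiv), benzene, rt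
Reagents that add atoms: none
Why: Copper hydride conjugate reduction: hydride adds to C4 axially, anti to the pseudo-equatorial C6 alkenyl group, so the methyl ends cis to it (4R); the isolated trisubstituted alkene is not touched.

Step 4
Reactants: 7 (4R,6R)-4-methyl-6-(2-methylprop-1-en-1-yl)oxan-2-one; 8 1-bromo-2-chloroethane
Product: 10 (3S,4R,6R)-3-(2-chloroethyl)-4-methyl-6-(2-methylprop-1-en-1-yl)oxan-2-one, via lithium enolate 9 (not isolated)
Conditions: LiN(i-Pr)2 (1.0 equiv), THF, −78 °C; DMPU, 8 (4 equiv), −78 to −20 °C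
Reagents that add atoms: none
Why: Lactone enolate alkylation (SN2 at the C–Br end): the electrophile enters anti to the neighbouring C4 methyl (3,4-trans, 3S), and one equivalent of base with excess dihalide avoids cyclopropane formation.

Step 5
Reactants: 10 (3S,4R,6R)-3-(2-chloroethyl)-4-methyl-6-(2-methylprop-1-en-1-yl)oxan-2-one
Product: 11 (3S,4R,6R)-3-(2-chloroethyl)-4-methyl-6-(2-methylprop-1-en-1-yl)oxan-2-ol
Conditions: i-Bu2AlH (1.1 equiv), CH2Cl2, −78 °C; aq. potassium sodium tartrate
Reagents that add atoms: none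
Why: Partial reduction of a δ-lactone to the lactol (the aluminium hemiacetal survives at −78 °C until work-up); the anomeric centre is a mixture and no other stereocentre is touched.

Step 6
Reactants: 12 (4S)-4-[(tert-butyldimethylsilyl)oxy]cyclopent-2-en-1-one; 13 (1-bromoethenyl)trimethylsilane
Product: 16 (4S)-4-[1-(trimethylsilyl)ethenyl]cyclopent-2-en-1-one, via Grignard reagent 14 (not isolated), via silyloxy ketone 15 (not isolated)
Conditions: 13, Mg, THF, 50 °C; CuI (10 mol%), then 12, −78 to −40 °C; aq. NH4Cl; crude 15, DBU, CH2Cl2, 0 °C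
Reagents that add atoms: none
Why: Copper-catalysed 1,4-addition of the α-silylvinyl Grignard anti to the silyloxy group (sets the future ring-fusion carbon), then E1cB loss of silanolate, which moves the enone and erases the carbinol centre.

Step 7
Reactants: 16 (4S)-4-[1-(trimethylsilyl)ethenyl]cyclopent-2-en-1-one
Product: 17 (4S)-4-(1-iodoethenyl)cyclopent-2-en-1-one
Conditions: N-iodosuccinimide, (CF3)2CHOH, 0 °C
Reagents that add atoms: N-iodosuccinimide, O=C1CCC(=O)N1I
Why: Electrophilic ipso-iododesilylation of the vinylsilane; the electron-poor enone alkene is inert and the stereocentre is not involved.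

Step 8
Reactants: 17 (4S)-4-(1-iodoethenyl)cyclopent-2-en-1-one; 11 (3S,4R,6R)-3-(2-chloroethyl)-4-methyl-6-(2-methylprop-1-en-1-yl)oxan-2-ol
Product: 20 (4R,5R)-5-[(1R,2S,3R,5R)-2-(2-chloroethyl)-1,5-dihydroxy-3,7-dimethyloct-6-en-1-yl]-4-(1-iodoethenyl)cyclopent-2-en-1-one, via lithium dienolate 18 (not isolated), via open-chain alkoxide aldehyde 19 (not isolated)
Conditions: 17, LiN(i-Pr)2 (1.05 equiv), THF, −78 °C; 11 pre-treated with LiN(i-Pr)2 (1.0 equiv, THF, −78 °C) added by cannula; −78 to −40 °C; AcOH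
Reagents that add atoms: none
Why: Lithium enolate aldol addition to a lactol reacting through its open hydroxy-aldehyde form: attack on the enolate face anti to the iodovinyl group (trans ring substituents), the chair Zimmerman–Traxler transition state of the E-enolate (anti aldol) and Felkin–Anh attack on the α-branched aldehyde all lead to the same diastereomer.

Step 9
Reactants: 20 (4R,5R)-5-[(1R,2S,3R,5R)-2-(2-chloroethyl)-1,5-dihydroxy-3,7-dimethyloct-6-en-1-yl]-4-(1-iodoethenyl)cyclopent-2-en-1-one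
Product: 21 (1S,4R,5R)-5-[(1R,2S,3R,5R)-2-(2-chloroethyl)-1,5-dihydroxy-3,7-dimethyloct-6-en-1-yl]-4-(1-iodoethenyl)-1-methylcyclopent-2-en-1-ol
Conditions: MeMgBr (5 equiv), CH2Cl2/Et2O, −78 °C
Reagents that add atoms: methylmagnesium bromide, C[Mg]Br
Why: Chelation-controlled Grignard 1,2-addition: the magnesium alkoxide of the β-hydroxyl chelates the ketone in a chair, and methyl attacks axially, anti to the ring C–H next to the carbonyl, which puts methyl cis to the carbinol side arm (1S).

Step 10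
Reactants: 21 (1S,4R,5R)-5-[(1R,2S,3R,5R)-2-(2-chloroethyl)-1,5-dihydroxy-3,7-dimethyloct-6-en-1-yl]-4-(1-iodoethenyl)-1-methylcyclopent-2-en-1-ol
Product: 23 (1S,3aR,7S,8R,8aR)-7-[(2R,4R)-4-hydroxy-6-methylhept-5-en-2-yl]-1-methyl-4-methylidene-1,3a,4,5,6,7,8,8a-octahydroazulene-1,8-diol, via primary iodide 22 (not isolated)
Conditions: NiBr2(MeOCH2CH2OMe) (20 mol%), 4,4′-di-tert-butyl-2,2′-bipyridine (20 mol%), NaI (1.5 equiv), Mn powder (4 equiv), DMA, 60 °C, 21 added over 12 h to 5 mM
Reagents that add atoms: none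
Why: Proposed new method: intramolecular nickel-catalysed reductive cross-electrophile coupling, in which zerovalent nickel inserts into the alkenyl C–I bond, the chloride is exchanged to the iodide in the flask and gives a primary alkyl radical by halogen abstraction, the radical is captured by the alkenylnickel and reductive elimination from trivalent nickel forms the C(sp2)–C(sp3) bond that closes the seven-membered ring and leaves the exocyclic methylene; the closest known reaction type is the intermolecular nickel/manganese coupling of vinyl halides with primary alkyl halides, which tolerates free hydroxyls; no stereocentre is formed and the trans ring fusion is already fixed.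

Step 11
Reactants: 23 (1S,3aR,7S,8R,8aR)-7-[(2R,4R)-4-hydroxy-6-methylhept-5-en-2-yl]-1-methyl-4-methylidene-1,3a,4,5,6,7,8,8a-octahydroazulene-1,8-diol
Product: 24 (2R,4R)-2-[(1S,3aR,7S,8R,8aR)-1,8-dihydroxy-1-methyl-4-methylidene-1,3a,4,5,6,7,8,8a-octahydroazulen-7-yl]-6-methylhept-5-en-4-yl acetate
Conditions: Ac2O (1.1 equiv), pyridine, DMAP (5 mol%), CH2Cl2, −20 °C
Reagents that add atoms: acetic anhydride, CC(=O)OC(C)=O
Why: DMAP-catalysed acylation under steric control: the side-chain allylic secondary hydroxyl reacts much faster than the ring hydroxyl flanked by two methine carbons and the tertiary hydroxyl.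

**Compound list**
1 | methyl 3-methylbut-2-enoate | COC(=O)C=C(C)C | starting material
2 | lithium 1-methoxy-3-methylbuta-1,3-dien-1-olate | [Li]OC(OC)=CC(C)=C | intermediate
3 | [(1-methoxy-3-methylbuta-1,3-dien-1-yl)oxy]trimethylsilane (E/Z mixture) | COC(O[Si](C)(C)C)=CC(C)=C | intermediate
4 | 3-methylbut-2-enal | CC(C)=CC=O | starting material
5 | monovalent copper alkoxide of methyl (2Z,5R)-5-hydroxy-3,7-dimethylocta-2,6-dienoate | COC(=O)/C=C(C)\C[C@@H](O[Cu])C=C(C)C | intermediate
6 | (6R)-4-methyl-6-(2-methylprop-1-en-1-yl)-5,6-dihydro-2H-pyran-2-one | O=C1O[C@@H](C=C(C)C)CC(C)=C1 | intermediate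
7 | (4R,6R)-4-methyl-6-(2-methylprop-1-en-1-yl)oxan-2-one (4,6-cis) | O=C1O[C@@H](C=C(C)C)C[C@@H](C)C1 | intermediate
8 | 1-bromo-2-chloroethane | ClCCBr | starting material
9 | lithium enolate of 7 | [Li]OC1=C[C@H](C)C[C@H](C=C(C)C)O1 | intermediate
10 | (3S,4R,6R)-3-(2-chloroethyl)-4-methyl-6-(2-methylprop-1-en-1-yl)oxan-2-one (3,4-trans, 4,6-cis) | O=C1O[C@@H](C=C(C)C)C[C@@H](C)[C@@H]1CCCl | intermediate
11 | (3S,4R,6R)-3-(2-chloroethyl)-4-methyl-6-(2-methylprop-1-en-1-yl)oxan-2-ol (both anomers) | OC1O[C@@H](C=C(C)C)C[C@@H](C)[C@@H]1CCCl | intermediate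
12 | (4S)-4-[(tert-butyldimethylsilyl)oxy]cyclopent-2-en-1-one | O=C1C=C[C@@H](O[Si](C)(C)C(C)(C)C)C1 | starting material
13 | (1-bromoethenyl)trimethylsilane | C=C(Br)[Si](C)(C)C | starting material
14 | [1-(trimethylsilyl)ethenyl]magnesium bromide | C=C([Mg]Br)[Si](C)(C)C | intermediate
15 | (3S,4S)-4-[(tert-butyldimethylsilyl)oxy]-3-[1-(trimethylsilyl)ethenyl]cyclopentan-1-one (trans) | O=C1C[C@H](C(=C)[Si](C)(C)C)[C@@H](O[Si](C)(C)C(C)(C)C)C1 | intermediate
16 | (4S)-4-[1-(trimethylsilyl)ethenyl]cyclopent-2-en-1-one | O=C1C=C[C@@H](C(=C)[Si](C)(C)C)C1 | intermediate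
17 | (4S)-4-(1-iodoethenyl)cyclopent-2-en-1-one | O=C1C=C[C@@H](C(I)=C)C1 | intermediate
18 | lithium dienolate of 17 | [Li]OC1=C[C@H](C(I)=C)C=C1 | intermediate
19 | lithium alkoxide of (2S,3R,5R)-2-(2-chloroethyl)-5-hydroxy-3,7-dimethyloct-6-enal | O=C[C@@H](CCCl)[C@H](C)C[C@H](C=C(C)C)O[Li] | intermediate
20 | (4R,5R)-5-[(1R,2S,3R,5R)-2-(2-chloroethyl)-1,5-dihydroxy-3,7-dimethyloct-6-en-1-yl]-4-(1-iodoethenyl)cyclopent-2-en-1-one | ClCC[C@@H]([C@H](C)C[C@H](C=C(C)C)O)[C@@H](O)[C@H]1[C@H](C(I)=C)C=CC1=O | intermediate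
21 | (1S,4R,5R)-5-[(1R,2S,3R,5R)-2-(2-chloroethyl)-1,5-dihydroxy-3,7-dimethyloct-6-en-1-yl]-4-(1-iodoethenyl)-1-methylcyclopent-2-en-1-ol | ClCC[C@@H]([C@H](C)C[C@H](C=C(C)C)O)[C@@H](O)[C@H]1[C@H](C(I)=C)C=C[C@]1(C)O | intermediate
22 | primary iodide of 21 (2-iodoethyl in place of 2-chloroethyl; same configuration) | ICC[C@@H]([C@H](C)C[C@H](C=C(C)C)O)[C@@H](O)[C@H]1[C@H](C(I)=C)C=C[C@]1(C)O | intermediate
23 | (1S,3aR,7S,8R,8aR)-7-[(2R,4R)-4-hydroxy-6-methylhept-5-en-2-yl]-1-methyl-4-methylidene-1,3a,4,5,6,7,8,8a-octahydroazulene-1,8-diol | C=C1CC[C@@H]([C@H](C)C[C@H](C=C(C)C)O)[C@@H](O)[C@H]2[C@H]1C=C[C@]2(C)O | intermediate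
24 | (2R,4R)-2-[(1S,3aR,7S,8R,8aR)-1,8-dihydroxy-1-methyl-4-methylidene-1,3a,4,5,6,7,8,8a-octahydroazulen-7-yl]-6-methylhept-5-en-4-yl acetate | C=C1CC[C@@H]([C@H](C)C[C@H](C=C(C)C)OC(C)=O)[C@@H](O)[C@H]2[C@H]1C=C[C@]2(C)O | target

**Step count and risks**

Total steps: 11. Longest linear sequence: 9 (steps 1–5, then 8–11); the second branch (steps 6–7) joins at step 8.

The three steps most likely to fail:

- **Step 10 (ring closure).** A seven-membered ring is closed on an unprotected triol. Reduction of the alkenyl iodide, oligomers, and tetrahydrofuran formation from the ring hydroxyl and the transient iodide all compete. The fallback is a polar palladium route that sets out from 21 and comes back at 23. Me3SiOSO2CF3/2,6-lutidine gives the tris(trimethylsilyl) ether F1. NaI in acetone gives the primary iodide F2. Zinc dust/LiCl in THF at 25 °C inserts only into the alkyl C–I bond to give the alkylzinc iodide F3 (not isolated). Pd(PPh3)4 then closes the ring by intramolecular Negishi coupling to the cyclised tris(trimethylsilyl) ether F4, and K2CO3/MeOH frees 23.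

- **Step 8 (aldol on a lactol).** The lactol may open too slowly, or quench the enolate. The fallback uses a protected open-chain aldehyde; it sets out from 10 and comes back at 20. MeNH(OMe)·HCl/Me3Al opens the lactone to the hydroxy Weinreb amide F5. Et3SiCl/imidazole gives the triethylsilyl ether F6. i-Bu2AlH at −78 °C gives the open-chain aldehyde F7. Aldol with enolate 18, under the same stereocontrol, gives the silyl-protected aldol F8, and pyridinium tosylate/MeOH removes the silyl group to give 20.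

- **Step 9 (face of methyl addition).** If chelation control is weak on the flexible monocycle, the C1 epimer forms. The fallback reverses the order; it sets out from 20 and comes back at 23. Ring closure under the step 10 conditions, through the primary iodide F9 (not isolated), gives the trans-fused bicyclic hydroxy enone F10. MeMgBr in CH2Cl2/Et2O at −78 °C then adds to this conformationally locked enone, where the hydroxyl is held next to the carbonyl and attack anti to the axial ring-fusion hydrogen gives 23.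

**Further compounds**
F1 | step 10 | tris(trimethylsilyl) ether of 21 | ClCC[C@@H]([C@H](C)C[C@H](C=C(C)C)O[Si](C)(C)C)[C@@H](O[Si](C)(C)C)[C@H]1[C@H](C(I)=C)C=C[C@]1(C)O[Si](C)(C)C
F2 | step 10 | primary iodide from F1 | ICC[C@@H]([C@H](C)C[C@H](C=C(C)C)O[Si](C)(C)C)[C@@H](O[Si](C)(C)C)[C@H]1[C@H](C(I)=C)C=C[C@]1(C)O[Si](C)(C)C
F3 | step 10 | alkylzinc iodide from F2 | I[Zn]CC[C@@H]([C@H](C)C[C@H](C=C(C)C)O[Si](C)(C)C)[C@@H](O[Si](C)(C)C)[C@H]1[C@H](C(I)=C)C=C[C@]1(C)O[Si](C)(C)C
F4 | step 10 | tris(trimethylsilyl) ether of 23 | C=C1CC[C@@H]([C@H](C)C[C@H](C=C(C)C)O[Si](C)(C)C)[C@@H](O[Si](C)(C)C)[C@H]2[C@H]1C=C[C@]2(C)O[Si](C)(C)C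
F5 | step 8 | (2S,3R,5R)-2-(2-chloroethyl)-5-hydroxy-N-methoxy-N,3,7-trimethyloct-6-enamide | CON(C)C(=O)[C@@H](CCCl)[C@H](C)C[C@H](C=C(C)C)O
F6 | step 8 | triethylsilyl ether of F5 | CON(C)C(=O)[C@@H](CCCl)[C@H](C)C[C@H](C=C(C)C)O[Si](CC)(CC)CC
F7 | step 8 | (2S,3R,5R)-2-(2-chloroethyl)-3,7-dimethyl-5-[(triethylsilyl)oxy]oct-6-enal | O=C[C@@H](CCCl)[C@H](C)C[C@H](C=C(C)C)O[Si](CC)(CC)CC
F8 | step 8 | side-chain triethylsilyl ether of 20 | ClCC[C@@H]([C@H](C)C[C@H](C=C(C)C)O[Si](CC)(CC)CC)[C@@H](O)[C@H]1[C@H](C(I)=C)C=CC1=O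
F9 | step 9 | primary iodide of 20 | ICC[C@@H]([C@H](C)C[C@H](C=C(C)C)O)[C@@H](O)[C@H]1[C@H](C(I)=C)C=CC1=O
F10 | step 9 | (3aR,7S,8R,8aR)-8-hydroxy-7-[(2R,4R)-4-hydroxy-6-methylhept-5-en-2-yl]-4-methylidene-3a,4,5,6,7,8-hexahydroazulen-1(8aH)-one | C=C1CC[C@@H]([C@H](C)C[C@H](C=C(C)C)O)[C@@H](O)[C@H]2[C@H]1C=CC2=O
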